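Readings and results come from a simulation for substances that don't exist; noise was put on by code.

The target, counted with its crystals, is what you want from this closed, stirred flask. The gas phase is held at one level throughout, so the question is how quickly the starting material turns over.

| flask | starting material | gas phase | remark | time |
|---|---|---|---|---|
| gamma | 0.74 M | 200 mM (held) | run made earlier |  |
| epsilon | 1.7 M | 200 mM (held) | run made earlier |  |
| flask | 1.1 M | 200 mM (held) |  | 15 h |

| run | time / h | target / % | crystals / % |
|---|---|---|---|
| gamma | 2.50 | 25 | 19 |
| gamma | 6.00 | 45 | 43 |
| gamma | 12.0 | 69 | 70 |
| gamma | 20.0 | 87 | 84 |
| epsilon | 5.00 | 37 | 39 |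
| epsilon | 10.0 | 62 | 63 |
| epsilon | 15.0 | 75 | 73 |
| epsilon | 20.0 | 89 | 86 |

(standard deviation of a reading: 1.5 percentage points)

- amounts and yields of target count crystals too
- given per volume of solution although it is solid: crystals
- at the start none of the gas phase is in solution

1. the target and crystals together standing at 15 h, as a percentage of the starting material charged
2. concentration of dissolved gas in solution at 15 h, in percent of saturation

Set gamma beside epsilon. Epsilon holds 2.30 times the starting material of gamma, yet at 20.0 h they read 87% and 89%, a gap of 2 percentage points against a scatter of 1.5 points per reading. For each reading, take the natural log of the charge over what remains, divide by the time, and average over the run: gamma gives 0.104 /h and epsilon 0.0980 /h. The two runs end alike because these means are close: with the gas held, each hour takes about the same share of what remains at both charges, which is pseudo-first-order behaviour. Together they give 0.101 /h, the mean fractional rate.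

For this flask, that rate gives 77.9% at 15 h. To see what replacing the curve by its mean costs, take each run's mean alone: for this flask at 15 h, epsilon's gives 77.0% and gamma's 79.0%, while epsilon's own reading at 15.0 h was 75%. Epsilon's larger charge asks more gas than this flask's, yet its mean stays close to gamma's, so you should expect dissolved gas in this flask near saturation.

The forecast says 77% and 98%, holding that “gas uptake is not limiting”; its yield lies just below this reckoning. The flask gives 78.1% and 98.9%.

    crystals ⇌ target, rate k1*(cs1 - [target]) while solid is left; crystals form when [target] > cs1 (solubility = 12.0 mM, k = 0.00906 /s)
    gas phase ⇌ dissolved gas, rate k2*(csat - [dissolved gas]) (kL = 0.00320 /s)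
    starting material + dissolved gas → target (k = 1.46 × 10⁻⁴ /M/s)
    dissolved gas + target → over-reacted product (k = 1.93 × 10⁻⁵ /M/s)

In this flask dissolved gas stood at 0.192 M at 1.50 h and 0.198 M at 15.0 h, while starting material and dissolved gas made target that fell out as crystals: at the later time target, crystals counted, stood at 78.1% of the charge and crystals at 76.9% of the charge. Over-reacted product reached 0.251% in the same time, which made no difference to the yield. The mean fractional rate leaves 22.0% of the starting material in this flask, and the flask holds 22%. Left until 25 h, the neighbouring flask should stand at 92.0% by the same rate, and it is computed at 92.0%.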